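**Strategy.** Ring B (C5, C6, C7, C8, C9, C10; labdane numbering) is grown from the cyclopentenone ring C5=C6–C8(=O)–C9–C10 of a hydrindenone. A β-oxido carbenoid 1,2-shift inserts C7 between C8 and C6. This exploits the 1,3-relationship of the C6 oxygen and the C8 methylene: the resulting enone offers C8=O for methylenation, C6 for conjugate oxygenation and C5 for the trans ring fusion. The precursor already carries the C4 ester, both quaternary methyl groups (one from an organocatalytic Michael addition, one from a palladium-catalysed decarboxylative allylation) and the dienyl side chain on C9.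

Key step: step 10

Remark: atoms carry labdane numbers (ring A: C1–C5 and C10; ring B: C5–C10; side chain C11–C16; C17 methylene carbon; C18 carboxyl carbon; C19 methyl on C4; C20 methyl on C10). The cinchona catalyst of step 2 is assumed to be taken in the pseudoenantiomeric form that gives the S centre; which form that is has to be established by experiment.

Step 1
Reactants: 1 methyl 2-methyl-3-oxopentanoate
Product: 2 2-(trimethylsilyl)ethyl 2-methyl-3-oxopentanoate (racemic)
Conditions: 2-(trimethylsilyl)ethanol, DMAP (cat.), toluene, reflux with removal of MeOH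
Reagents that add atoms: 2-(trimethylsilyl)ethanol, C[Si](C)(C)CCO
Why: DMAP-catalysed transesterification of a β-keto ester exchanges the methyl ester for a fluoride-labile ester that can be removed at the end beside an acetate; no stereocentre is set.

Step 2
Reactants: 2 2-(trimethylsilyl)ethyl 2-methyl-3-oxopentanoate; 3 acrolein
Product: 5 2-(trimethylsilyl)ethyl (1S)-1,3-dimethyl-2-oxocyclohex-3-ene-1-carboxylate, via Michael adduct 4 (not isolated)
Conditions: 9-O-(9-phenanthryl)cupreidine or its cupreine pseudoenantiomer (10 mol%), CH2Cl2, −25 °C; then piperidinium acetate, toluene, 80 °C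
Reagents that add atoms: none
Why: A bifunctional cinchona-catalysed Michael addition of the α-methyl β-keto ester to acrolein should set the quaternary centre C4 (S) by catalyst control, and the keto aldehyde then closes ring A by intramolecular aldol condensation (6-enolexo, Robinson-type annulation) of the ketone CH2 (C10) onto the aldehyde (C1).

Step 3
Reactants: 5 2-(trimethylsilyl)ethyl (1S)-1,3-dimethyl-2-oxocyclohex-3-ene-1-carboxylate
Product: 7 prop-2-en-1-yl (6S)-2,6-dimethyl-6-{[2-(trimethylsilyl)ethoxy]carbonyl}cyclohex-1-en-1-yl carbonate, via lithium enolate 6 (not isolated)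
Conditions: LiBH(s-Bu)3, THF, −78 °C; then allyl chloroformate, −78 to 0 °C
Reagents that add atoms: allyl chloroformate, C=CCOC(=O)Cl
Why: Conjugate hydride reduction of the β-unsubstituted enone gives the tetrasubstituted enolate regiospecifically (1,2-attack is blocked by the quaternary C4), and O-acylation traps it as the allyl enol carbonate; C4 is untouched.

Step 4
Reactants: 7 prop-2-en-1-yl (6S)-2,6-dimethyl-6-{[2-(trimethylsilyl)ethoxy]carbonyl}cyclohex-1-en-1-yl carbonate
Product: 8 2-(trimethylsilyl)ethyl (1S,3S)-1,3-dimethyl-2-oxo-3-(prop-2-en-1-yl)cyclohexane-1-carboxylate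
Conditions: Pd2(dba)3 (2.5 mol%), (S)-t-BuPHOX (6 mol%), THF, 25 °C
Reagents that add atoms: none
Why: Palladium-catalysed decarboxylative asymmetric allylic alkylation (Tsuji type): recombination of the allylpalladium enolate at C10 is steered by the phosphinooxazoline ligand, the ligand enantiomer that gives (S)-2-allyl-2-methylcyclohexanone in the parent case, so the new quaternary centre C10 should form by catalyst control with the C4 and C10 methyl groups cis.

Step 5
Reactants: 8 2-(trimethylsilyl)ethyl (1S,3S)-1,3-dimethyl-2-oxo-3-(prop-2-en-1-yl)cyclohexane-1-carboxylate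
Product: 9 2-(trimethylsilyl)ethyl (1S,3S)-1,3-dimethyl-2-oxo-3-(2-oxopropyl)cyclohexane-1-carboxylate
Conditions: PdCl2 (cat.), CuCl, O2 (1 atm), DMF/H2O, 23 °C
Reagents that add atoms: water, O
Why: Tsuji–Wacker oxidation converts the terminal alkene into the methyl ketone (Markovnikov hydroxypalladation) and gives the 1,4-diketone; no stereocentre changes.

Step 6
Reactants: 9 2-(trimethylsilyl)ethyl (1S,3S)-1,3-dimethyl-2-oxo-3-(2-oxopropyl)cyclohexane-1-carboxylate
Product: 10 2-(trimethylsilyl)ethyl (4S,7aS)-4,7a-dimethyl-2-oxo-2,4,5,6,7,7a-hexahydro-1H-indene-4-carboxylate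
Conditions: KOt-Bu, t-BuOH/THF, 50 °C
Reagents that add atoms: none
Why: Intramolecular aldol condensation (5-enolexo): the methyl-ketone enolate (C6) attacks the ring ketone C5 and dehydration gives the cyclopentenone, a closure that is precedented for 2-oxopropyl cyclohexanones flanked by two quaternary carbons; C4 and C10 cannot epimerise.

Step 7
Reactants: 11 (2E)-3-methylpent-2-en-4-yn-1-ol
Product: 12 (2E)-3-methylpenta-2,4-dien-1-ol
Conditions: H2 (1 atm), Pd/CaCO3 poisoned with Pb(OAc)2 (Lindlar catalyst), quinoline, hexane/EtOAc, 0 °C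
Reagents that add atoms: none
Why: Lindlar semi-hydrogenation of the terminal alkyne should stop at the vinyl group and leave the trisubstituted E alkene untouched.

Step 8
Reactants: 12 (2E)-3-methylpenta-2,4-dien-1-ol
Product: 13 (3E)-5-bromo-3-methylpenta-1,3-diene
Conditions: CBr4, PPh3, CH2Cl2, 0 °C
Reagents that add atoms: carbon tetrabromide, BrC(Br)(Br)Br
Why: Appel bromination of the primary allylic alcohol under neutral conditions should keep the E geometry and avoid allylic transposition.

Step 9
Reactants: 10 2-(trimethylsilyl)ethyl (4S,7aS)-4,7a-dimethyl-2-oxo-2,4,5,6,7,7a-hexahydro-1H-indene-4-carboxylate; 13 (3E)-5-bromo-3-methylpenta-1,3-diene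
Product: 14 2-(trimethylsilyl)ethyl (4S,7aS)-4,7a-dimethyl-1-[(2E)-3-methylpenta-2,4-dien-1-yl]-2-oxo-2,4,5,6,7,7a-hexahydro-1H-indene-4-carboxylate (both epimers at C9)
Conditions: LiN(i-Pr)2, THF, −78 °C; then 13, DMPU, −78 to −20 °C
Reagents that add atoms: none
Why: α'-Alkylation of the cross-conjugated lithium enolate (C9 is the only acidic position because C4 and C10 are quaternary) with the primary allylic bromide by SN2 installs the complete side chain; the configuration at C9 is left open here because step 10 equilibrates it.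

Step 10
Reactants: 14 2-(trimethylsilyl)ethyl (4S,7aS)-4,7a-dimethyl-1-[(2E)-3-methylpenta-2,4-dien-1-yl]-2-oxo-2,4,5,6,7,7a-hexahydro-1H-indene-4-carboxylate
Product: 17 2-(trimethylsilyl)ethyl (1S,4aR,5S,8aS)-1,4a-dimethyl-5-[(2E)-3-methylpenta-2,4-dien-1-yl]-6-oxo-1,2,3,4,4a,5,6,8a-octahydronaphthalene-1-carboxylate, via alkoxide adduct 15 (not isolated), via β,γ-enone 16 (not isolated)
Conditions: CH2Br2, lithium 2,2,6,6-tetramethylpiperidide, THF, −78 °C; n-BuLi, −78 to 0 °C; aq NH4Cl; then DBU, CH2Cl2, 23 °C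
Reagents that add atoms: dibromomethane, BrCBr
Why: Dibromomethyllithium, formed in the presence of the ketone, adds 1,2 to C8 (the β-carbon C5 is fully substituted, so conjugate addition is blocked) and bromine–lithium exchange turns the adduct into a β-oxido carbenoid. The alkenyl carbon C6 migrates from C8 to the carbenoid carbon (the future C7) with loss of LiBr, a semipinacol-type 1,2-shift; the closest known reaction type is the β-oxido carbenoid homologation of cyclic ketones and enones, the carbenoid relative of the Tiffeneau–Demjanov ring enlargement. No ring is closed from a chain: the five-membered ring C5–C6–C8–C9–C10 becomes the six-membered ring B by insertion of one carbon, first as the lithium dienolate and, after protonation at C7, as the β,γ-enone. DBU moves the double bond into conjugation: C5 should be protonated on the face opposite the two syn-axial methyl groups on C4 and C10, which gives the trans ring fusion, and C9, now α to the ketone, should settle in the equatorial configuration cis to the C10 methyl. The step needs migration of C6 and not of C9; the higher migratory aptitude of an sp2 carbon and the congestion around the tertiary C9 next to the quaternary C10 should secure it.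

Step 11
Reactants: 17 2-(trimethylsilyl)ethyl (1S,4aR,5S,8aS)-1,4a-dimethyl-5-[(2E)-3-methylpenta-2,4-dien-1-yl]-6-oxo-1,2,3,4,4a,5,6,8a-octahydronaphthalene-1-carboxylate
Product: 19 2-(trimethylsilyl)ethyl (1S,4aR,5S,8R,8aS)-8-hydroxy-1,4a-dimethyl-5-[(2E)-3-methylpenta-2,4-dien-1-yl]-6-oxodecahydronaphthalene-1-carboxylate, via boronate 18 (not isolated)
Conditions: B2pin2, CuCl (cat.), DPEphos, NaOt-Bu (cat.), MeOH, THF, 23 °C; then NaBO3·4H2O, THF/H2O, 23 °C
Reagents that add atoms: bis(pinacolato)diboron (boron of 18 only), CC1(C)OB(OC1(C)C)B1OC(C)(C)C(C)(C)O1; sodium perborate (oxygen of 19), O=BO[O-].[Na+]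
Why: Copper-catalysed conjugate borylation: the borylcopper species should add to C6 from the face of H5, opposite the two syn-axial methyl groups on C4 and C10, and stereoretentive oxidation of the C–B bond then gives the equatorial 6-hydroxyl; the electron-poor enone should react far faster than the unactivated diene.

Step 12
Reactants: 19 2-(trimethylsilyl)ethyl (1S,4aR,5S,8R,8aS)-8-hydroxy-1,4a-dimethyl-5-[(2E)-3-methylpenta-2,4-dien-1-yl]-6-oxodecahydronaphthalene-1-carboxylate
Product: 20 2-(trimethylsilyl)ethyl (1S,4aR,5S,8R,8aS)-8-(acetyloxy)-1,4a-dimethyl-5-[(2E)-3-methylpenta-2,4-dien-1-yl]-6-oxodecahydronaphthalene-1-carboxylate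
Conditions: Ac2O, pyridine, DMAP (cat.), CH2Cl2, 0 °C
Reagents that add atoms: acetic anhydride, CC(=O)OC(C)=O
Why: DMAP-catalysed acetylation of the secondary alcohol, run cold and without delay so that neither β-elimination nor lactonisation onto the C18 ester competes; no stereocentre changes.

Step 13
Reactants: 20 2-(trimethylsilyl)ethyl (1S,4aR,5S,8R,8aS)-8-(acetyloxy)-1,4a-dimethyl-5-[(2E)-3-methylpenta-2,4-dien-1-yl]-6-oxodecahydronaphthalene-1-carboxylate
Product: 21 2-(trimethylsilyl)ethyl (1S,4aS,5R,8R,8aS)-8-(acetyloxy)-1,4a-dimethyl-6-methylidene-5-[(2E)-3-methylpenta-2,4-dien-1-yl]decahydronaphthalene-1-carboxylate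
Conditions: Zn, CH2Br2, TiCl4, THF; then 20, CH2Cl2, 0 to 23 °C
Reagents that add atoms: dibromomethane, BrCBr
Why: Lombardo methylenation (geminal zinc–titanium methylene reagent) should convert the hindered C8 ketone into the exocyclic methylene under non-basic conditions, so the β-acetoxy group is not eliminated and C9 is not epimerised.

Step 14
Reactants: 21 2-(trimethylsilyl)ethyl (1S,4aS,5R,8R,8aS)-8-(acetyloxy)-1,4a-dimethyl-6-methylidene-5-[(2E)-3-methylpenta-2,4-dien-1-yl]decahydronaphthalene-1-carboxylate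
Product: 22 (1S,4aS,5R,8R,8aS)-8-(acetyloxy)-1,4a-dimethyl-6-methylidene-5-[(2E)-3-methylpenta-2,4-dien-1-yl]decahydronaphthalene-1-carboxylic acid (CNP0240327.3)
Conditions: Bu4NF, THF, 0 to 23 °C; then cold 0.1 M HCl
Reagents that add atoms: none
Why: Fluoride attacks silicon and the ester fragments by β-elimination to ethene, fluorotrimethylsilane and the carboxylate, conditions that should leave the hindered acetate, the diene and the exocyclic alkene intact; brief cold acid liberates the acid.

**Compound list**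

1 | methyl 2-methyl-3-oxopentanoate | CCC(=O)C(C)C(=O)OC | starting material
2 | 2-(trimethylsilyl)ethyl 2-methyl-3-oxopentanoate (racemic) | CCC(=O)C(C)C(=O)OCC[Si](C)(C)C | intermediate
3 | acrolein | C=CC=O | starting material
4 | 2-(trimethylsilyl)ethyl (2S)-2-methyl-3-oxo-2-(3-oxopropyl)pentanoate (Michael adduct, not isolated) | CCC(=O)[C@](C)(CCC=O)C(=O)OCC[Si](C)(C)C | intermediate
5 | 2-(trimethylsilyl)ethyl (1S)-1,3-dimethyl-2-oxocyclohex-3-ene-1-carboxylate | CC1=CCC[C@](C)(C(=O)OCC[Si](C)(C)C)C1=O | intermediate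
6 | lithium (6S)-2,6-dimethyl-6-{[2-(trimethylsilyl)ethoxy]carbonyl}cyclohex-1-en-1-olate (not isolated) | [Li+].[O-]C1=C(C)CCC[C@]1(C)C(=O)OCC[Si](C)(C)C | intermediate
7 | prop-2-en-1-yl (6S)-2,6-dimethyl-6-{[2-(trimethylsilyl)ethoxy]carbonyl}cyclohex-1-en-1-yl carbonate | C=CCOC(=O)OC1=C(C)CCC[C@]1(C)C(=O)OCC[Si](C)(C)C | intermediate
8 | 2-(trimethylsilyl)ethyl (1S,3S)-1,3-dimethyl-2-oxo-3-(prop-2-en-1-yl)cyclohexane-1-carboxylate (methyl groups cis) | C=CC[C@]1(C)CCC[C@](C)(C(=O)OCC[Si](C)(C)C)C1=O | intermediate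
9 | 2-(trimethylsilyl)ethyl (1S,3S)-1,3-dimethyl-2-oxo-3-(2-oxopropyl)cyclohexane-1-carboxylate | CC(=O)C[C@]1(C)CCC[C@](C)(C(=O)OCC[Si](C)(C)C)C1=O | intermediate
10 | 2-(trimethylsilyl)ethyl (4S,7aS)-4,7a-dimethyl-2-oxo-2,4,5,6,7,7a-hexahydro-1H-indene-4-carboxylate | C1C(=O)C=C2[C@@]1(C)CCC[C@]2(C)C(=O)OCC[Si](C)(C)C | intermediate
11 | (2E)-3-methylpent-2-en-4-yn-1-ol | C#C/C(C)=C/CO | starting material
12 | (2E)-3-methylpenta-2,4-dien-1-ol | C=C/C(C)=C/CO | intermediate
13 | (3E)-5-bromo-3-methylpenta-1,3-diene | C=C/C(C)=C/CBr | intermediate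
14 | 2-(trimethylsilyl)ethyl (4S,7aS)-4,7a-dimethyl-1-[(2E)-3-methylpenta-2,4-dien-1-yl]-2-oxo-2,4,5,6,7,7a-hexahydro-1H-indene-4-carboxylate (both epimers at the side-chain carbon C9, which is set in step 10) | C=C/C(C)=C/CC1C(=O)C=C2[C@@]1(C)CCC[C@]2(C)C(=O)OCC[Si](C)(C)C | intermediate
15 | lithium alkoxide of the 1,2-adduct of dibromomethyllithium to the ketone of 14 (2-dibromomethyl-2-oxido hydrindene, not isolated) | C=C/C(C)=C/CC1C([O-])(C(Br)Br)C=C2[C@@]1(C)CCC[C@]2(C)C(=O)OCC[Si](C)(C)C.[Li+] | intermediate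
16 | 2-(trimethylsilyl)ethyl (1S,4aS)-1,4a-dimethyl-5-[(2E)-3-methylpenta-2,4-dien-1-yl]-6-oxo-1,2,3,4,4a,5,6,7-octahydronaphthalene-1-carboxylate (β,γ-enone, both C9 epimers, not isolated) | C=C/C(C)=C/CC1C(=O)CC=C2[C@@]1(C)CCC[C@]2(C)C(=O)OCC[Si](C)(C)C | intermediate
17 | 2-(trimethylsilyl)ethyl (1S,4aR,5S,8aS)-1,4a-dimethyl-5-[(2E)-3-methylpenta-2,4-dien-1-yl]-6-oxo-1,2,3,4,4a,5,6,8a-octahydronaphthalene-1-carboxylate (trans-fused, side chain cis to the C10 methyl) | C=C/C(C)=C/C[C@@H]1C(=O)C=C[C@H]2[C@@]1(C)CCC[C@]2(C)C(=O)OCC[Si](C)(C)C | intermediate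
18 | 2-(trimethylsilyl)ethyl (1S,4aR,5S,8R,8aS)-1,4a-dimethyl-5-[(2E)-3-methylpenta-2,4-dien-1-yl]-6-oxo-8-(4,4,5,5-tetramethyl-1,3,2-dioxaborolan-2-yl)decahydronaphthalene-1-carboxylate (not isolated) | C=C/C(C)=C/C[C@@H]1C(=O)C[C@@H](B3OC(C)(C)C(C)(C)O3)[C@H]2[C@@]1(C)CCC[C@]2(C)C(=O)OCC[Si](C)(C)C | intermediate
19 | 2-(trimethylsilyl)ethyl (1S,4aR,5S,8R,8aS)-8-hydroxy-1,4a-dimethyl-5-[(2E)-3-methylpenta-2,4-dien-1-yl]-6-oxodecahydronaphthalene-1-carboxylate | C=C/C(C)=C/C[C@@H]1C(=O)C[C@@H](O)[C@H]2[C@@]1(C)CCC[C@]2(C)C(=O)OCC[Si](C)(C)C | intermediate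
20 | 2-(trimethylsilyl)ethyl (1S,4aR,5S,8R,8aS)-8-(acetyloxy)-1,4a-dimethyl-5-[(2E)-3-methylpenta-2,4-dien-1-yl]-6-oxodecahydronaphthalene-1-carboxylate | C=C/C(C)=C/C[C@@H]1C(=O)C[C@@H](OC(C)=O)[C@H]2[C@@]1(C)CCC[C@]2(C)C(=O)OCC[Si](C)(C)C | intermediate
21 | 2-(trimethylsilyl)ethyl (1S,4aS,5R,8R,8aS)-8-(acetyloxy)-1,4a-dimethyl-6-methylidene-5-[(2E)-3-methylpenta-2,4-dien-1-yl]decahydronaphthalene-1-carboxylate | C=C/C(C)=C/C[C@@H]1C(=C)C[C@@H](OC(C)=O)[C@H]2[C@@]1(C)CCC[C@]2(C)C(=O)OCC[Si](C)(C)C | intermediate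
22 | (1S,4aS,5R,8R,8aS)-8-(acetyloxy)-1,4a-dimethyl-6-methylidene-5-[(2E)-3-methylpenta-2,4-dien-1-yl]decahydronaphthalene-1-carboxylic acid (CNP0240327.3) | C=C/C(C)=C/C[C@@H]1C(=C)C[C@@H](OC(C)=O)[C@H]2[C@@]1(C)CCC[C@]2(C)C(=O)O | target

**Step count and risks**

Total step count: 14. Longest linear sequence: 12 (steps 1–6 and 9–14; steps 7–8 make the side-chain bromide).

Most likely to fail, in this order:

- **Step 10.** The ketone may be enolised instead of attacked, the alkyl carbon C9 may migrate instead of the alkenyl carbon C6, or butyllithium may attack the ester. Fallback from 14: addition of (phenylselanyl)methyllithium (from bis(phenylselanyl)methane and n-BuLi) to the ketone should give β-hydroxy selenide F1. Methylation at selenium (MeOTf) turns it into a selenonium leaving group, and the same alkenyl 1,2-shift then gives β,γ-enone 16. This re-enters the route at the DBU treatment that leads to 17.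

- **Step 11.** The borylcopper species may also attack the side-chain diene or add from the wrong face, and the new 6-hydroxyl may lactonise onto the C18 ester or be lost by β-elimination during the basic oxidation. Fallback from 17: Weitz–Scheffer epoxidation (t-BuOOH, DBU) on the face of H5 should give the 6,7-epoxy ketone F2. Reductive cleavage of the C7–O bond next to the ketone with SmI2 (THF/MeOH, −90 °C) then gives hydroxy ketone 19 under neutral conditions, and the route continues with step 12.

- **Step 2.** Enantioselectivity may be low for an acyclic β-keto ester, acrolein may polymerise, and a retro-Michael reaction during the condensation may erode the centre. Fallback from 2: condensation with D-valine diethylamide (the valine enantiomer being chosen for the S centre) gives the enamino ester F3. Its Cu(OAc)2·H2O-catalysed Michael addition to acrolein under auxiliary control, followed by mild acid hydrolysis, should give keto aldehyde 4. This is cyclised to 5 as in step 2.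

Further compounds
F1 | step 10 | 2-(trimethylsilyl)ethyl (4S,7aS)-2-hydroxy-4,7a-dimethyl-1-[(2E)-3-methylpenta-2,4-dien-1-yl]-2-[(phenylselanyl)methyl]-2,4,5,6,7,7a-hexahydro-1H-indene-4-carboxylate | C=C/C(C)=C/CC1C(O)(C[Se]c3ccccc3)C=C2[C@@]1(C)CCC[C@]2(C)C(=O)OCC[Si](C)(C)C
F2 | step 11 | 2-(trimethylsilyl)ethyl 6,7-epoxy-8-oxo derivative of 17 with the epoxide oxygen on the face of H5 (labdane numbering) | C=C/C(C)=C/C[C@@H]1C(=O)[C@H]3O[C@H]3[C@H]2[C@@]1(C)CCC[C@]2(C)C(=O)OCC[Si](C)(C)C
F3 | step 2 | 2-(trimethylsilyl)ethyl (2Z)-3-{[(2R)-1-(diethylamino)-3-methyl-1-oxobutan-2-yl]amino}-2-methylpent-2-enoate | CC/C(N[C@H](C(C)C)C(=O)N(CC)CC)=C(C)/C(=O)OCC[Si](C)(C)C
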